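**Strategy.** The cyclohexane ring of the hydrindane (indane numbering; C4 bears Me/OH, C7 bears Br, C7a bears Me) is assembled from two three-carbon units: C5–C4–C3a enters as a 2-methylenepropane-1,3-diyl bis-acetate (its exocyclic CH2 is the later handle for C4) and C6–C7–C7a as a methyl ketone with two nucleophilic α-carbons. A single palladium-catalysed double allylic alkylation of the acyclic keto bis-acetate forms C3a–C7a, which closes the cyclopentane and creates the quaternary centre, and then C5–C6, which closes the cyclohexanone. The precursor carries only the C2/C3 stereocentres. Afterwards the C7 ketone is turned into the equatorial bromide, the methylene into the C4 carbinol, and the bromocyclohexylidene ring is attached by olefination.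

Key step: step 8

Remark: β denotes the face of the 7a-methyl group and α the opposite face; TBS = tert-butyldimethylsilyl. The methyl-bearing carbon that becomes C7a is carried as an epimer pair through steps 1–7 because step 8 enolises it. The enantiomer of the iridium ligand is the one that gives the (2R,3R) diol 7.

Step 1
Reactants: 1 (E)-2-methylbut-2-en-1-ol; 2 triethyl orthoacetate
Product: 4 ethyl 3,4-dimethylpent-4-enoate (racemic), via mixed ketene acetal 3 (not isolated)
Conditions: EtCO2H (cat.), 140 °C, EtOH distilled off
Reagents that add atoms: none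
Why: Johnson–Claisen [3,3] rearrangement of the mixed ketene acetal delivers the two-carbon ester unit to C3 of the allyl system, and the new methine is racemic, which is harmless because it is later the enolised α-carbon.

Step 2
Reactants: 4 ethyl 3,4-dimethylpent-4-enoate
Product: 5 3,4-dimethylpent-4-enal (racemic)
Conditions: i-Bu2AlH, CH2Cl2, −78 °C
Reagents that add atoms: none
Why: Partial hydride reduction of the ester (aluminium hydride reduction at low temperature) should stop at the aldehyde through the stable tetrahedral aluminate; no stereocentre is touched.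

Step 3
Reactants: 5 3,4-dimethylpent-4-enal; 6 4-ethenyl-1,3-dioxolan-2-one
Product: 7 (2R,3R)-2-ethenyl-5,6-dimethylhept-6-ene-1,3-diol (anti; C5 epimer pair)
Conditions: [Ir(cod)Cl]2 (2.5 mol %), (S)-Cl,MeO-BIPHEP (5 mol %), 4-cyano-3-nitrobenzoic acid (10 mol %), Cs2CO3 (20 mol %), propan-2-ol (2 equiv), THF, 60 °C
Reagents that add atoms: none
Why: Iridium-catalysed transfer-hydrogenative anti-(hydroxymethyl)allylation: the (E)-σ-allyl iridium species formed from 6 with loss of CO2 adds to the aldehyde through a chair transition state, so the anti 2-vinyl-1,3-diol forms with catalyst control of both new centres (future C2 and C3).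

Step 4
Reactants: 7 (2R,3R)-2-ethenyl-5,6-dimethylhept-6-ene-1,3-diol
Product: 8 1,3-bis-O-TBS ether of 7
Conditions: TBSCl (2.4 equiv), imidazole, DMF, rt
Reagents that add atoms: tert-butyldimethylsilyl chloride, CC(C)(C)[Si](C)(C)Cl
Why: Silyl ether formation protects both hydroxyls against the later enolate, organometallic and oxidation steps; configuration is unchanged.

Step 5
Reactants: 8 1,3-bis-O-TBS ether of 7
Product: 9 3-(TBSO)-2-(TBSOCH2)-5-methyl-6-oxoheptanal
Conditions: O3, CH2Cl2, −78 °C; then PPh3
Reagents that add atoms: ozone, [O-][O+]=O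
Why: Ozonolysis with reductive work-up cleaves both alkenes, unveiling the methyl ketone from the isopropenyl group and the α-branched aldehyde from the vinyl group under neutral, non-epimerising conditions.

Step 6
Reactants: 9 3-(TBSO)-2-(TBSOCH2)-5-methyl-6-oxoheptanal; 10 2-bromoprop-2-en-1-ol
Product: 11 7,9-dihydroxy-3-methyl-8-methylidene-5-(TBSO)-6-(TBSOCH2)nonan-2-one
Conditions: CrCl2 (6 equiv), NiCl2 (2 mol %), DMSO, rt
Reagents that add atoms: none
Why: Nozaki–Hiyama–Kishi coupling: the alkenylchromium species adds to the aldehyde and leaves the methyl ketone alone, and the new carbinol centre may form as a mixture because it is later ionised to a π-allyl complex.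

Step 7
Reactants: 11 keto diol
Product: 12 7,9-diacetoxy-3-methyl-8-methylidene-5-(TBSO)-6-(TBSOCH2)nonan-2-one
Conditions: Ac2O, pyridine, DMAP (cat.), CH2Cl2, rt
Reagents that add atoms: acetic anhydride, CC(=O)OC(C)=O
Why: Acylation turns both allylic hydroxyls into leaving groups for palladium; no stereocentre is affected.

Step 8
Reactants: 12 keto bis-acetate
Product: 14 7a-methyl-4-methylidene-2-(TBSO)-3-(TBSOCH2)octahydro-1H-inden-7-one (trans-fused), via acetylcyclopentane allylic acetate 13 (not isolated)
Conditions: Pd(PPh3)4 (10 mol %), 1,1,3,3-tetramethylguanidine (2.5 equiv), 1,4-dioxane, 80 °C, high dilution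
Reagents that add atoms: none
Why: Zerovalent palladium ionises the two allylic acetates reversibly to 2-substituted π-allyl complexes, and the guanidinium enolates of the ketone attack them from the face opposite to the metal: first the more substituted α-carbon (future C7a) on the substituted allyl terminus (C3a), then the methyl α′-carbon (C6) on the second π-allyl (C5), with acetate as the only leaving group. The closest known reaction type is the palladium-catalysed α,α′-annulation (double Tsuji–Trost alkylation, formal [3+3]) of ketones or β-keto esters with 2-methylenepropane-1,3-diyl diacetate, run here within one molecule so that both rings form. The cyclopentane closes 5-exo at the proximal allyl terminus (C3a–C7a) in preference to the seven-membered alternative, and the cyclohexanone then closes by a six-membered enolate alkylation in which both termini of the symmetrical π-allyl give the same methylenecyclohexanone (C5–C6). C3a is set trans to the CH2OTBS-bearing C3 because the π-allyl faces interconvert (π–σ–π) and the less crowded cyclisation wins, whatever the configuration of the starting carbinol acetate. C7a is set by the face of the planar enolate: its ion-paired acetyl arm is expected to turn away from the propenyl unit on C3a, leaving the methyl group cis to it, which after the second closure is the trans ring fusion, and the racemic α-centre of 12 is erased by enolisation. The step needs C- over O-alkylation, five- over seven-membered closure and this enolate-face selectivity; the first two follow from ring size and soft π-allyl chemistry, the third is the uncertain one and can be reinforced with a chiral bisphosphine ligand.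

Step 9
Reactants: 14 hydrindan-7-one
Product: 15 enol triflate of 14 (7-trifloxy-6-ene)
Conditions: KN(SiMe3)2, THF, −78 °C; then PhNTf2
Reagents that add atoms: N-phenylbis(trifluoromethanesulfonimide), O=S(=O)(N(c1ccccc1)S(=O)(=O)C(F)(F)F)C(F)(F)F
Why: Enol triflate formation: the ketone can only enolise toward C6 because C7a is quaternary, so a single regioisomer should form.

Step 10
Reactants: 15 enol triflate
Product: 16 7-bromo-7a-methyl-4-methylidene-2-(TBSO)-3-(TBSOCH2)-2,3,3a,4,5,7a-hexahydro-1H-indene
Conditions: Ni(cod)2 (10 mol %), NaBr (3 equiv), DMA–THF, rt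
Reagents that add atoms: sodium bromide, [Na+].[Br-]
Why: Nickel-catalysed halogenation of an enol triflate (oxidative addition, halide exchange, reductive elimination) should give the alkenyl bromide without moving the double bond.

Step 11
Reactants: 16 alkenyl bromide with exocyclic methylene
Product: 17 7-bromo-7a-methyl-2-(TBSO)-3-(TBSOCH2)-1,2,3,3a,5,7a-hexahydro-4H-inden-4-one
Conditions: O3, CH2Cl2–pyridine, −78 °C (indicator end-point); then PPh3
Reagents that add atoms: ozone, [O-][O+]=O
Why: Ozonolysis should be selective for the electron-rich 1,1-disubstituted alkene over the bromine-deactivated trisubstituted one and gives the C4 ketone.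

Step 12
Reactants: 17 C4 ketone
Product: 18 7-bromo-4α,7a-dimethyl-2-(TBSO)-3-(TBSOCH2)-2,3,3a,4,5,7a-hexahydro-1H-inden-4β-ol
Conditions: MeMgBr, CeCl3, THF, −78 °C
Reagents that add atoms: methylmagnesium bromide, C[Mg]Br
Why: Carbonyl 1,2-addition of the weakly basic organocerium reagent should occur from the equatorial α face because the axial β approach is blocked 1,3-diaxially by the 7a-methyl group, placing OH axial (β) and the new methyl equatorial without epimerising C3a.

Step 13
Reactants: 18 alkenyl bromide tertiary alcohol
Product: 19 7β-bromo-4α,7a-dimethyl-2-(TBSO)-3-(TBSOCH2)octahydro-1H-inden-4β-ol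
Conditions: Co(acac)2 (25 mol %), t-BuOOH, Et3SiH, cyclohexa-1,4-diene, n-PrOH, rt, argon
Reagents that add atoms: none
Why: Cobalt hydride hydrogen-atom-transfer hydrogenation of an alkenyl halide: H-atom transfer to C6 gives the α-bromo radical at C7, which should take hydrogen from cyclohexadiene along the open axial α trajectory anti to the 7a-methyl group, leaving bromine equatorial (β).

Step 14
Reactants: 19 bis-TBS ether
Product: 20 primary alcohol (3-CH2OH; 2-OTBS retained)
Conditions: HF·pyridine, pyridine, THF, 0 °C
Reagents that add atoms: none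
Why: Selective desilylation: the unhindered primary silyl ether should cleave much faster than the secondary one.

Step 15
Reactants: 20 primary alcohol
Product: 21 aldehyde (3-CHO; 2-OTBS)
Conditions: Dess–Martin periodinane, NaHCO3, CH2Cl2, 0 °C
Reagents that add atoms: none
Why: Dess–Martin oxidation under buffered conditions should give the α-branched aldehyde without epimerising C3 and leaves the tertiary alcohol untouched.

Step 16
Reactants: 22 methyl acetoacetate; 23 1-bromo-3-methylbut-2-ene
Product: 24 methyl 7-methyl-3-oxooct-6-enoate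
Conditions: NaH, then n-BuLi, THF, 0 °C; 23; aq. HCl quench
Reagents that add atoms: none
Why: Alkylation of the acetoacetate dianion takes place at the more nucleophilic terminal (γ) carbon with the allylic bromide.

Step 17
Reactants: 24 methyl 7-methyl-3-oxooct-6-enoate
Product: 25 methyl 3-bromo-2,2-dimethyl-6-oxocyclohexane-1-carboxylate (racemic)
Conditions: Et2SBr·SbCl5Br (1.1 equiv), MeNO2, −25 °C
Reagents that add atoms: bromodiethylsulfonium bromopentachloroantimonate, CC[S+](Br)CC.Cl[Sb-](Cl)(Cl)(Cl)(Cl)Br
Why: Bromonium-induced cation–olefin cyclisation: Br+ adds to the trisubstituted alkene and the tertiary cation is captured by the enol carbon of the β-keto ester through a chair, so bromine ends equatorial next to the new gem-dimethyl carbon (racemic).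

Step 18
Reactants: 25 bromo keto ester
Product: 26 4-bromo-3,3-dimethylcyclohexan-1-one (racemic)
Conditions: LiCl, H2O, DMSO, 130 °C
Reagents that add atoms: none
Why: Krapcho dealkoxycarbonylation removes the ester, and the neopentyl-type secondary bromide should resist substitution by chloride.

Step 19
Reactants: 26 4-bromo-3,3-dimethylcyclohexan-1-one (racemic)
Product: 27 (1S,4S)-4-bromo-3,3-dimethylcyclohexan-1-ol
Conditions: (S)-selective ketoreductase (NADPH-dependent alcohol dehydrogenase), NADP+ (cat.), propan-2-ol, phosphate buffer pH 7, 30 °C; chromatographic removal of the (1S,4R) diastereomer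
Reagents that add atoms: none
Why: Enzymatic carbonyl reduction by a ketoreductase should set the carbinol centre as (S) in both enantiomers of the ketone, turning the racemate into two separable diastereomers, of which the (1S,4S) one carries the required (S)-CHBr centre.

Step 20
Reactants: 27 (1S,4S)-4-bromo-3,3-dimethylcyclohexan-1-ol
Product: 28 5-{[(1R,4S)-4-bromo-3,3-dimethylcyclohexyl]sulfanyl}-1-phenyl-1H-tetrazole
Conditions: 1-phenyl-1H-tetrazole-5-thiol, PPh3, diisopropyl azodicarboxylate, THF, 0 °C to rt
Reagents that add atoms: 1-phenyl-1H-tetrazole-5-thiol, Sc1nnnn1-c1ccccc1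
Why: Mitsunobu thioetherification with inversion at C1, a centre that is later destroyed.

Step 21
Reactants: 28 tetrazolyl sulfide
Product: 29 5-{[(1R,4S)-4-bromo-3,3-dimethylcyclohexyl]sulfonyl}-1-phenyl-1H-tetrazole
Conditions: H2O2 (30 %), (NH4)6Mo7O24 (cat.), EtOH, rt
Reagents that add atoms: hydrogen peroxide, OO
Why: Molybdate-catalysed sulfide oxidation gives the sulfone needed for the olefination without touching the bromide.

Step 22
Reactants: 21 aldehyde; 29 tetrazolyl sulfone
Product: 30 2-O-TBS derivative of the target (E alkene)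
Conditions: 29 (1.5 equiv), KN(SiMe3)2 (2.5 equiv), DME, −60 °C to rt; separation of the Z isomer on AgNO3-impregnated silica
Reagents that add atoms: none
Why: Julia–Kocienski olefination: the metallated sulfone adds to the aldehyde, and Smiles rearrangement with loss of SO2 and the tetrazolate gives the trisubstituted exocyclic alkene, in which the E isomer (C3 substituent anti to the CH2 next to the gem-dimethyl carbon) is expected to be favoured only modestly.

Step 23
Reactants: 30 2-O-TBS derivative of the target
Product: 31 target
Conditions: HF·pyridine, THF, rt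
Reagents that add atoms: none
Why: Fluoride-mediated desilylation of the secondary silyl ether under non-basic conditions spares the secondary bromides and the tertiary alcohol.

**Compound list**

1 | (E)-2-methylbut-2-en-1-ol | C/C=C(\C)CO | starting material
2 | triethyl orthoacetate | CCOC(C)(OCC)OCC | starting material
3 | 1-ethoxy-1-[(E)-2-methylbut-2-enyloxy]ethene (mixed ketene acetal) | C=C(OCC)OC/C(C)=C/C | intermediate
4 | ethyl 3,4-dimethylpent-4-enoate (racemic) | CCOC(=O)CC(C)C(C)=C | intermediate
5 | 3,4-dimethylpent-4-enal (racemic) | O=CCC(C)C(C)=C | intermediate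
6 | 4-ethenyl-1,3-dioxolan-2-one (racemic) | C=CC1COC(=O)O1 | starting material
7 | (2R,3R)-2-ethenyl-5,6-dimethylhept-6-ene-1,3-diol (anti; C5 epimer pair) | OC[C@@H](C=C)[C@H](O)CC(C)C(C)=C | intermediate
8 | 1,3-bis-O-TBS ether of 7 | CC(C)(C)[Si](C)(C)OC[C@@H](C=C)[C@H](O[Si](C)(C)C(C)(C)C)CC(C)C(C)=C | intermediate
9 | 3-(TBSO)-2-(TBSOCH2)-5-methyl-6-oxoheptanal (C2/C3 as in 7) | CC(C)(C)[Si](C)(C)OC[C@@H](C=O)[C@H](O[Si](C)(C)C(C)(C)C)CC(C)C(C)=O | intermediate
10 | 2-bromoprop-2-en-1-ol | OCC(Br)=C | starting material
11 | 7,9-dihydroxy-3-methyl-8-methylidene-5-(TBSO)-6-(TBSOCH2)nonan-2-one (C5/C6 as in 7; C3 and C7 mixtures) | CC(C)(C)[Si](C)(C)OC[C@@H](C(O)C(=C)CO)[C@H](O[Si](C)(C)C(C)(C)C)CC(C)C(C)=O | intermediate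
12 | 7,9-diacetoxy analogue of 11 (keto bis-acetate) | CC(C)(C)[Si](C)(C)OC[C@@H](C(OC(C)=O)C(=C)COC(C)=O)[C@H](O[Si](C)(C)C(C)(C)C)CC(C)C(C)=O | intermediate
13 | 2-[2-acetyl-2-methyl-4-(TBSO)-5-(TBSOCH2)cyclopentyl]prop-2-enyl acetate (acetyl trans to the propenyl unit; propenyl trans to CH2OTBS; OTBS cis to CH2OTBS) | CC(C)(C)[Si](C)(C)OC[C@@H]1[C@H](O[Si](C)(C)C(C)(C)C)C[C@](C)(C(C)=O)[C@H]1C(=C)COC(C)=O | intermediate
14 | 7a-methyl-4-methylidene-2-(TBSO)-3-(TBSOCH2)octahydro-1H-inden-7-one (trans-fused: 7a-Me β, 3a-H α; 2-OTBS α; 3-CH2OTBS α) | CC(C)(C)[Si](C)(C)OC[C@@H]1[C@H](O[Si](C)(C)C(C)(C)C)C[C@]2(C)C(=O)CCC(=C)[C@@H]12 | intermediate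
15 | enol triflate of 14 (7-trifloxy-6-ene) | CC(C)(C)[Si](C)(C)OC[C@@H]1[C@H](O[Si](C)(C)C(C)(C)C)C[C@]2(C)C(OS(=O)(=O)C(F)(F)F)=CCC(=C)[C@@H]12 | intermediate
16 | 7-bromo-6-ene with 4-methylidene (alkenyl bromide) | CC(C)(C)[Si](C)(C)OC[C@@H]1[C@H](O[Si](C)(C)C(C)(C)C)C[C@]2(C)C(Br)=CCC(=C)[C@@H]12 | intermediate
17 | 7-bromo-6-en-4-one | CC(C)(C)[Si](C)(C)OC[C@@H]1[C@H](O[Si](C)(C)C(C)(C)C)C[C@]2(C)C(Br)=CCC(=O)[C@@H]12 | intermediate
18 | 7-bromo-6-ene, 4β-OH, 4α-Me tertiary alcohol | CC(C)(C)[Si](C)(C)OC[C@@H]1[C@H](O[Si](C)(C)C(C)(C)C)C[C@]2(C)C(Br)=CC[C@@](C)(O)[C@@H]12 | intermediate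
19 | 7β-bromo-4α,7a-dimethyl-2α-(TBSO)-3α-(TBSOCH2)octahydro-1H-inden-4β-ol | CC(C)(C)[Si](C)(C)OC[C@@H]1[C@H](O[Si](C)(C)C(C)(C)C)C[C@]2(C)[C@@H](Br)CC[C@@](C)(O)[C@@H]12 | intermediate
20 | primary alcohol (3α-CH2OH; 2α-OTBS) | OC[C@@H]1[C@H](O[Si](C)(C)C(C)(C)C)C[C@]2(C)[C@@H](Br)CC[C@@](C)(O)[C@@H]12 | intermediate
21 | aldehyde (3α-CHO; 2α-OTBS) | O=C[C@@H]1[C@H](O[Si](C)(C)C(C)(C)C)C[C@]2(C)[C@@H](Br)CC[C@@](C)(O)[C@@H]12 | intermediate
22 | methyl acetoacetate | COC(=O)CC(C)=O | starting material
23 | 1-bromo-3-methylbut-2-ene | CC(C)=CCBr | starting material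
24 | methyl 7-methyl-3-oxooct-6-enoate | COC(=O)CC(=O)CCC=C(C)C | intermediate
25 | methyl 3-bromo-2,2-dimethyl-6-oxocyclohexane-1-carboxylate (racemic) | COC(=O)C1C(=O)CCC(Br)C1(C)C | intermediate
26 | 4-bromo-3,3-dimethylcyclohexan-1-one (racemic) | CC1(C)CC(=O)CCC1Br | intermediate
27 | (1S,4S)-4-bromo-3,3-dimethylcyclohexan-1-ol | CC1(C)C[C@@H](O)CC[C@@H]1Br | intermediate
28 | 5-{[(1R,4S)-4-bromo-3,3-dimethylcyclohexyl]sulfanyl}-1-phenyl-1H-tetrazole | CC1(C)C[C@H](Sc2nnnn2-c2ccccc2)CC[C@@H]1Br | intermediate
29 | 5-{[(1R,4S)-4-bromo-3,3-dimethylcyclohexyl]sulfonyl}-1-phenyl-1H-tetrazole | CC1(C)C[C@H](S(=O)(=O)c2nnnn2-c2ccccc2)CC[C@@H]1Br | intermediate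
30 | 2-O-TBS derivative of the target | CC1(C)C/C(=C/[C@@H]2[C@H](O[Si](C)(C)C(C)(C)C)C[C@]3(C)[C@@H](Br)CC[C@@](C)(O)[C@@H]23)CC[C@@H]1Br | intermediate
31 | target | CC1(C)C/C(=C/[C@@H]2[C@H](O)C[C@]3(C)[C@@H](Br)CC[C@@](C)(O)[C@@H]23)CC[C@@H]1Br | target

**Totals.** Total step count: 23. Longest linear sequence: 17 (steps 1–15, 22, 23).

**Steps most likely to fail**

1. Step 8. The enolate may attack with poor face selectivity at C7a, which would give the cis-fused isomer, and seven-membered closure may compete with the cyclopentane closure. The fallback sets out from 12 and comes back at 14, with ligand control instead of substrate control and the two closures separated. The more substituted trimethylsilyl enol ether F1 is made from 12 (Me3SiCl, NaI, Et3N, MeCN). It is cyclised with Pd2(dba)3, a chiral DACH-phenyl bisphosphine and Bu4N[Ph3SiF2], so that the ligand selects the enolate face. Monocycle 13 is now isolated and purified, then closed to 14 with Pd(PPh3)4 and tetramethylguanidine.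

2. Step 13. The radical reduction may lose bromine by over-reduction, or hydrogen may be delivered to the wrong face of the C7 radical. The fallback sets out from 18 and comes back at 19 by a different mechanism: heterogeneous syn-hydrogenation (H2, Rh/Al2O3, EtOAc, K2CO3), which adds both hydrogens from the open α face. No new compound arises (F0).

3. Step 22. The sulfone anion may discriminate poorly between the two ring-methylene branches during addition and elimination, giving E/Z mixtures. The fallback sets out from 20 (and 27) and comes back at 30 by a Horner–Wittig sequence with isolable adducts. Alcohol 20 is converted into the iodide F2 (I2, PPh3, imidazole) and then the diphenylphosphine oxide F3 (LiPPh2, then H2O2). Alcohol 27 is oxidised with Dess–Martin periodinane to (S)-4-bromo-3,3-dimethylcyclohexan-1-one F4. Lithiated F3 (n-BuLi, THF, −78 °C) adds to F4; the β-hydroxyphosphine oxide diastereomers are separated, and the syn-eliminating isomer F5 is treated with NaH in DMF to give only the E alkene 30.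

Further compounds
F1 | step 8 | more substituted trimethylsilyl enol ether of 12 | CC(C)(C)[Si](C)(C)OC[C@@H](C(OC(C)=O)C(=C)COC(C)=O)[C@H](O[Si](C)(C)C(C)(C)C)CC(C)=C(C)O[Si](C)(C)C
F0 | step 13 | none | none
F2 | step 22 | primary iodide from 20 (3α-CH2I; 2α-OTBS) | IC[C@@H]1[C@H](O[Si](C)(C)C(C)(C)C)C[C@]2(C)[C@@H](Br)CC[C@@](C)(O)[C@@H]12
F3 | step 22 | diphenylphosphine oxide from F2 (3α-CH2P(O)Ph2) | O=P(C[C@@H]1[C@H](O[Si](C)(C)C(C)(C)C)C[C@]2(C)[C@@H](Br)CC[C@@](C)(O)[C@@H]12)(c1ccccc1)c1ccccc1
F4 | step 22 | (S)-4-bromo-3,3-dimethylcyclohexan-1-one | CC1(C)CC(=O)CC[C@@H]1Br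
F5 | step 22 | β-hydroxyphosphine oxide adduct of F3 and F4 (the separated diastereomer that syn-eliminates to the E alkene; the two new centres are not assigned) | CC1(C)CC(O)(C([C@@H]2[C@H](O[Si](C)(C)C(C)(C)C)C[C@]3(C)[C@@H](Br)CC[C@@](C)(O)[C@@H]23)P(=O)(c2ccccc2)c2ccccc2)CC[C@@H]1Br
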